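**Plan**

Numbering: the upper flavan has O1, C2, C3, C4 and rings A (benzo), B (catechol), C (pyran). The lower flavan is primed, with rings D (benzo: C4a', C5', C6', C7', C8', C8a'), E (catechol), F (pyran). The halves are joined C4–C6'. An oxygen is named after its carbon (O3, O7'). α is the face of ring C or F that carries the 2-aryl group, β the other face.
Cuts: six O–benzyl bonds and C4'–H come first. O1'–C2' (epoxide opening) and C4a'–C4' (aryl anion plus amide) then remove rings F and E. C7'–C8' and C5'–C6' dissolve ring D. O3–C7' (oxygen insertion), C3–C7' and C4–C6' ([2+2]) follow, and C2–aryl is cut last.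
Enabling feature: ring D is a resorcinol whose C6'–C7' edge is the α-carbon and the carbonyl carbon of a γ-lactone closed through O3. The five-membered ring C3–O3–C7'–C6'–C4 can only be cis-fused to ring C, so the 3,4-cis relation is locked before the arene exists. The missing C8'–C8a'–C4a'–C5' is the carbon chain of 4-methoxybut-3-en-2-one.
Forward: ring A is bought and ring C receives ring B. A cyclobutanone and then the lactone are fused onto C3–C4. Ring D is folded from lactone plus butenone, ring E arrives with an enone chain, and ring F closes last.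
Stereochemistry: C2 comes from a chiral palladium catalyst. C3 and C4 come from suprafacial ketene addition anti to ring B followed by a retentive oxygen insertion. C3' comes from poly-L-leucine, C2' from trans-selective epoxide opening, and C4' from equatorial attack of a hindered hydride.

Key step: step 8

Assumption: (R)-t-BuPyOx is taken to steer the aryl group to the face of the chromone that gives the (2S)-flavanone; if the sense is the reverse, the (S)-ligand is used and nothing else changes.

**Step 1**
Reactants: 1 7-hydroxy-4H-chromen-4-one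
Product: 2 7-(benzyloxy)-4H-chromen-4-one
Conditions: BnBr, K2CO3, DMF, 60 °C
Reagents that add atoms: benzyl bromide, BrCc1ccccc1
Why: Williamson ether synthesis on an acidic phenol para to the carbonyl group; the benzyl ether lasts until the final hydrogenolysis.

**Step 2**
Reactants: 2 7-(benzyloxy)-4H-chromen-4-one; 3 [3,4-bis(benzyloxy)phenyl]boronic acid
Product: 4 (2S)-7-(benzyloxy)-2-[3,4-bis(benzyloxy)phenyl]chroman-4-one
Conditions: Pd(OCOCF3)2 (5 mol %), (R)-t-BuPyOx (6 mol %), NH4PF6 (30 mol %), H2O (5 equiv), ClCH2CH2Cl, 60 °C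
Reagents that add atoms: none
Why: Palladium-catalysed asymmetric conjugate addition of an arylboronic acid to a chromone, a known entry to flavanones, in which the aryl–palladium species adds to C2 on the face left open by the tert-butyl group of the ligand and water protonates the palladium enolate, setting C2 as S.

**Step 3**
Reactants: 4 (2S)-flavanone
Product: 5 (2S,4S)-7-(benzyloxy)-2-[3,4-bis(benzyloxy)phenyl]chroman-4-ol (2,4-cis)
Conditions: NaBH4, THF–MeOH, 0 °C
Reagents that add atoms: none
Why: Borohydride reduction of an aryl ketone by axial attack should give mainly the equatorial 2,4-cis alcohol, and the C4 configuration is irrelevant because the next step erases it.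

**Step 4**
Reactants: 5 (2S,4S)-flavan-4-ol
Product: 6 (2S)-7-(benzyloxy)-2-[3,4-bis(benzyloxy)phenyl]-2H-chromene (flav-3-ene)
Conditions: Burgess reagent (MeO2C–N(−)–SO2–N(+)Et3), toluene, 50 °C, dark
Reagents that add atoms: none
Why: Burgess dehydration, in which the C4 sulfamate loses a syn hydrogen of C3 in a neutral intramolecular elimination, so that neither acid (which could ionise the allylic and benzylic C2–O1 bond) nor base reaches the C2 centre.

**Step 5**
Reactants: 6 (2S)-flav-3-ene; 7 trichloroacetyl chloride
Product: 9 tri-O-benzylflavan bearing a cis-fused dichlorocyclobutanone on the β face (C3–C(=O)–CCl2–C4; 2-aryl α), via dichloroketene 8 (not isolated)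
Conditions: Zn–Cu couple, Et2O–DME, rt, slow addition of 7, dark
Reagents that add atoms: none
Why: Thermal [2+2] ketene cycloaddition to an electron-rich cis-styrene bond, in which the ketene carbonyl carbon bonds to the nucleophilic C3 and CCl2 to the benzylic C4, the alkene reacts suprafacially (3,4-cis) and the approach is anti to the C2 aryl group, which sets C3 and C4.

**Step 6**
Reactants: 9 dichlorocyclobutanone
Product: 10 cis-fused cyclobutanone (C3–C(=O)–CH2–C4 on the β face; 2-aryl α)
Conditions: Zn dust, AcOH, rt
Reagents that add atoms: none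
Why: Reductive dechlorination of an α,α-dichloroketone through zinc enolates that acetic acid protonates, with a ring fusion that can only stay cis in a four-membered ring.

**Step 7**
Reactants: 10 cyclobutanone
Product: 11 (2R,3S,4S) γ-lactone cis-fused across C3–C4 on the β face (C3–O3–C(=O)–CH2–C4) of 7-(benzyloxy)-2-[3,4-bis(benzyloxy)phenyl]chroman
Conditions: 30% H2O2, AcOH, 0 °C
Reagents that add atoms: hydrogen peroxide, OO
Why: Baeyer–Villiger oxidation, fast for strained cyclobutanones, in which the secondary C3 migrates in preference to the CH2 group and with retention, so that O3 arrives on the β face.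

**Step 8**
Reactants: 11 γ-lactone; 12 (E)-4-methoxybut-3-en-2-one
Product: 16 (2R,3S,4S)-7-(benzyloxy)-2-[3,4-bis(benzyloxy)phenyl]-4-(2,4-dihydroxyphenyl)chroman-3-ol, via lithium enolate 13 (not isolated), via diketo enol ether 14 (not isolated), via formyl diketone 15 (not isolated)
Conditions: 12 (2.5 equiv), LiN(SiMe3)2 (3.5 equiv), THF, −78 °C; add 11, −78 → 0 °C; then MeOH, KOH (10 equiv), argon, 65 °C; 1 M HCl to pH 5
Reagents that add atoms: none
Why: Proposed new method: the kinetic enolate 13 attacks the lactone carbonyl C7' through its methylene carbon C8', the tetrahedral adduct collapses with release of O3 as an alkoxide, and the surplus amide deprotonates diketone 14 at C8', which makes the acylation irreversible. In hot methanolic KOH the vinylogous ester carbon C5' is unmasked to the formyl group of 15, the small equilibrium share of the C6' enolate adds to it, and loss of water followed by enolisation gives the bis-phenolate of 16, the only irreversible exit from the manifold. The closest known reactions are the Claisen acylation of ketone enolates by lactones, the acylation of this very enolate by acid chlorides, and the alkali-induced aldol aromatisation of 2,4,6-triketones (also when released from 4-pyranones) to resorcinols; new are the merger in one flask and a singly activated methylene as aldol donor toward a masked aldehyde. Ring D closes in the 6-(enolexo)-exo-trig mode at C5'. No stereocentre is formed, and C2, C3 and C4 are safe because none of them is acidic, C4 never becomes cationic and ring B carries no free phenol that could open ring C. The step needs C- over O-cyclisation: attack of O7' on C5' gives a 4-pyranone that hydroxide reopens at C5', potassium in methanol does not hold the diketonate in the chelated extended shape that keeps C6' away from C5', and C8' cannot compete because it would close a four-membered ring, so the place of every ring D carbon is fixed by the chain.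

**Step 9**
Reactants: 16 4-(2,4-dihydroxyphenyl)flavan-3-ol
Product: 17 the C4a' bromide: 4-(5-bromo-2,4-dihydroxyphenyl) analogue of 16 (stereocentres unchanged)
Conditions: NBS (1.0 equiv), CH2Cl2–THF, −78 °C
Reagents that add atoms: N-bromosuccinimide, O=C1CCC(=O)N1Br
Why: Electrophilic aromatic bromination, in which the free resorcinol ring D reacts far faster than the ether rings A and B, and C4a' (para to O7', ortho to O8a') is favoured over C8', which is wedged between the two hydroxyl groups.

**Step 10**
Reactants: 17 bromoresorcinol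
Product: 18 4-[5-bromo-2,4-bis(methoxymethoxy)phenyl] analogue of 16 with O3–H free
Conditions: MOMCl (2.4 equiv), i-Pr2NEt, CH2Cl2, 0 °C → rt
Reagents that add atoms: chloromethyl methyl ether, COCCl
Why: Acetal protection of the two phenols under amine base (the hindered secondary O3–H reacts far more slowly and a stray O3 acetal would fall off in step 14), giving groups that tolerate n-BuLi, stabilise a neighbouring aryllithium and leave under mild acid.

**Step 11**
Reactants: 19 3,4-bis(benzyloxy)benzaldehyde; 20 diethyl {2-[methoxy(methyl)amino]-2-oxoethyl}phosphonate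
Product: 21 (E)-3-[3,4-bis(benzyloxy)phenyl]-N-methoxy-N-methylprop-2-enamide
Conditions: NaH, THF, 0 °C → rt
Reagents that add atoms: none
Why: Horner–Wadsworth–Emmons olefination with a stabilised phosphonate anion, which is E-selective with aromatic aldehydes.

**Step 12**
Reactants: 18 aryl bromide; 21 Weinreb cinnamamide
Product: 23 (E)-chalcone: ring D of 18 carrying at C4a' the group C(=O)–CH=CH–[3,4-bis(benzyloxy)phenyl], via dilithiated arene 22 (not isolated)
Conditions: n-BuLi (2.1 equiv), THF, −78 °C; then 21; sat. aq NH4Cl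
Reagents that add atoms: none
Why: Bromine–lithium exchange (after deprotonation of O3–H) is faster than metalation of benzyl ethers at −78 °C and places the carbanion at C4a', where direct lithiation would choose C8', and the chelated adduct of the Weinreb ketone synthesis stops at the enone by 1,2-addition.

**Step 13**
Reactants: 23 chalcone
Product: 24 (αR,βS)-trans-epoxide of 23 (Cα becomes C3', Cβ becomes C2')
Conditions: poly-L-leucine, urea·H2O2, DBU, THF, rt
Reagents that add atoms: hydrogen peroxide as its urea adduct, OO.NC(N)=O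
Why: Juliá–Colonna epoxidation, in which hydroperoxide adds to the enone held at the helical peptide and poly-L-leucine delivers the (αR,βS)-epoxide of (E)-chalcones including 2'-(methoxymethoxy) ones, so that C3' is set under catalyst control and a minor isomer would be a separable diastereomer.

**Step 14**
Reactants: 24 chalcone epoxide
Product: 25 (2'R,3'R)-2',3'-trans-dihydroflavonol (rings D, E, F complete; C4' ketone; O7'–H, O3'–H and O3–H free; five benzyl ethers)
Conditions: HCl (1.25 M in MeOH), THF, 45 °C
Reagents that add atoms: none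
Why: Acid removes both MOM acetals and the freed O8a' phenol opens the epoxide at its p-alkoxybenzylic carbon in a 6-endo closure known for 2'-protected chalcone epoxides, C3' keeping its C–O bond and C2' ending trans (diequatorial) whether by inversion or through the benzylic cation, while the acyl group now on ring D shields the C4–C6' bond from protonolysis.

**Step 15**
Reactants: 25 dihydroflavonol
Product: 26 O7'-benzyl ether of 25 (six benzyl ethers)
Conditions: BnBr (1.1 equiv), K2CO3 (1.2 equiv), DMF, rt, argon
Reagents that add atoms: benzyl bromide, BrCc1ccccc1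
Why: Williamson ether synthesis on the only phenol left, whose acidity (para to the ketone) lets a weak base suffice so that C3' is not enolised, and whose capping keeps the ketone electrophilic for the next step.

**Step 16**
Reactants: 26 hexabenzyl dihydroflavonol
Product: 27 hexabenzyl ether of the target, lower unit (2'R,3'S,4'S), 2',3'-trans-3',4'-cis diol
Conditions: LiBH(s-Bu)3 (5 equiv), THF, −78 °C; sat. aq NH4Cl
Reagents that add atoms: none
Why: Reduction of a conformationally fixed six-membered ketone by a hindered trialkylborohydride, which avoids the β face guarded by the axial H-2' and attacks equatorially from the α face, giving the axial 4'β-hydroxyl cis to O3'.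

**Step 17**
Reactants: 27 hexabenzyl ether
Product: 28 the target, (2R,3S,4S)-2-(3,4-dihydroxyphenyl)-4-[(2R,3S,4S)-2-(3,4-dihydroxyphenyl)-3,4,7-trihydroxychroman-6-yl]chroman-3,7-diol
Conditions: H2 (1 atm), Pd(OH)2/C, THF–MeOH, rt, stopped after six equivalents of H2
Reagents that add atoms: none
Why: Hydrogenolysis of aryl benzyl ethers, which in neutral medium at 1 atm are cleaved much faster than a benzylic alcohol, the ring C–O bonds or the C4–C6' bond.

**Compound list**

1 | 7-hydroxy-4H-chromen-4-one | O=c1ccoc2cc(O)ccc12 | starting material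
2 | 7-(benzyloxy)-4H-chromen-4-one | O=c1ccoc2cc(OCc3ccccc3)ccc12 | intermediate
3 | [3,4-bis(benzyloxy)phenyl]boronic acid | OB(O)c1ccc(OCc2ccccc2)c(OCc2ccccc2)c1 | starting material
4 | (2S)-7-(benzyloxy)-2-[3,4-bis(benzyloxy)phenyl]chroman-4-one | c1ccccc1COc1ccc2c(c1)O[C@H](c1ccc(OCc4ccccc4)c(OCc4ccccc4)c1)CC2=O | intermediate
5 | (2S,4S)-7-(benzyloxy)-2-[3,4-bis(benzyloxy)phenyl]chroman-4-ol | c1ccccc1COc1ccc2c(c1)O[C@H](c1ccc(OCc4ccccc4)c(OCc4ccccc4)c1)C[C@@H]2O | intermediate
6 | (2S)-7-(benzyloxy)-2-[3,4-bis(benzyloxy)phenyl]-2H-chromene | c1ccccc1COc1ccc2c(c1)O[C@H](c1ccc(OCc4ccccc4)c(OCc4ccccc4)c1)C=C2 | intermediate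
7 | trichloroacetyl chloride | ClC(Cl)(Cl)C(Cl)=O | starting material
8 | dichloroketene | ClC(Cl)=C=O | intermediate
9 | β-face cis-fused dichlorocyclobutanone (C=O on C3, CCl2 on C4) | c1ccccc1COc1ccc2c(c1)O[C@H](c1ccc(OCc4ccccc4)c(OCc4ccccc4)c1)[C@@H]3[C@H]2C(Cl)(Cl)C3=O | intermediate
10 | β-face cis-fused cyclobutanone (C=O on C3, CH2 on C4) | c1ccccc1COc1ccc2c(c1)O[C@H](c1ccc(OCc4ccccc4)c(OCc4ccccc4)c1)[C@@H]3[C@H]2CC3=O | intermediate
11 | (2R,3S,4S) cis-fused γ-lactone across C3–C4 | c1ccccc1COc1ccc2c(c1)O[C@H](c1ccc(OCc4ccccc4)c(OCc4ccccc4)c1)[C@@H](O3)[C@H]2CC3=O | intermediate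
12 | (E)-4-methoxybut-3-en-2-one | CO/C=C/C(C)=O | starting material
13 | lithium (E)-4-methoxybuta-1,3-dien-2-olate | [Li+].C=C([O-])/C=C/OC | intermediate
14 | 4-[(5E)-6-methoxy-2,4-dioxohex-5-en-1-yl]flavan-3-ol (upper unit as in 16) | c1ccccc1COc1ccc2c(c1)O[C@H](c1ccc(OCc4ccccc4)c(OCc4ccccc4)c1)[C@@H](O)[C@H]2CC(=O)CC(=O)/C=C/OC | intermediate
15 | 4-(2,4,6-trioxohexyl)flavan-3-ol (upper unit as in 16) | c1ccccc1COc1ccc2c(c1)O[C@H](c1ccc(OCc4ccccc4)c(OCc4ccccc4)c1)[C@@H](O)[C@H]2CC(=O)CC(=O)CC=O | intermediate
16 | (2R,3S,4S)-7-(benzyloxy)-2-[3,4-bis(benzyloxy)phenyl]-4-(2,4-dihydroxyphenyl)chroman-3-ol | c1ccccc1COc1ccc2c(c1)O[C@H](c1ccc(OCc4ccccc4)c(OCc4ccccc4)c1)[C@@H](O)[C@H]2c1ccc(O)cc1O | intermediate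
17 | 4-(5-bromo-2,4-dihydroxyphenyl) analogue of 16 | c1ccccc1COc1ccc2c(c1)O[C@H](c1ccc(OCc4ccccc4)c(OCc4ccccc4)c1)[C@@H](O)[C@H]2c1cc(Br)c(O)cc1O | intermediate
18 | 4-[5-bromo-2,4-bis(methoxymethoxy)phenyl] analogue of 16 | c1ccccc1COc1ccc2c(c1)O[C@H](c1ccc(OCc4ccccc4)c(OCc4ccccc4)c1)[C@@H](O)[C@H]2c1cc(Br)c(OCOC)cc1OCOC | intermediate
19 | 3,4-bis(benzyloxy)benzaldehyde | O=Cc1ccc(OCc2ccccc2)c(OCc2ccccc2)c1 | starting material
20 | diethyl {2-[methoxy(methyl)amino]-2-oxoethyl}phosphonate | CCOP(=O)(CC(=O)N(C)OC)OCC | starting material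
21 | (E)-3-[3,4-bis(benzyloxy)phenyl]-N-methoxy-N-methylprop-2-enamide | CON(C)C(=O)/C=C/c1ccc(OCc2ccccc2)c(OCc2ccccc2)c1 | intermediate
22 | C4a'-lithio O3-lithium alkoxide derived from 18 | c1ccccc1COc1ccc2c(c1)O[C@H](c1ccc(OCc4ccccc4)c(OCc4ccccc4)c1)[C@@H](O[Li])[C@H]2c1cc([Li])c(OCOC)cc1OCOC | intermediate
23 | (E)-chalcone on C4a' | c1ccccc1COc1ccc2c(c1)O[C@H](c1ccc(OCc4ccccc4)c(OCc4ccccc4)c1)[C@@H](O)[C@H]2c1cc(C(=O)/C=C/c5ccc(OCc4ccccc4)c(OCc4ccccc4)c5)c(OCOC)cc1OCOC | intermediate
24 | (αR,βS)-chalcone epoxide | c1ccccc1COc1ccc2c(c1)O[C@H](c1ccc(OCc4ccccc4)c(OCc4ccccc4)c1)[C@@H](O)[C@H]2c1cc(C(=O)[C@@H]3O[C@H]3c5ccc(OCc4ccccc4)c(OCc4ccccc4)c5)c(OCOC)cc1OCOC | intermediate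
25 | (2'R,3'R)-dihydroflavonol with free O7'–H | c1ccccc1COc1ccc2c(c1)O[C@H](c1ccc(OCc4ccccc4)c(OCc4ccccc4)c1)[C@@H](O)[C@H]2c1cc3c(cc1O)O[C@H](c1ccc(OCc4ccccc4)c(OCc4ccccc4)c1)[C@@H](O)C3=O | intermediate
26 | hexabenzyl (2'R,3'R)-dihydroflavonol | c1ccccc1COc1ccc2c(c1)O[C@H](c1ccc(OCc4ccccc4)c(OCc4ccccc4)c1)[C@@H](O)[C@H]2c1cc3c(cc1OCc4ccccc4)O[C@H](c1ccc(OCc4ccccc4)c(OCc4ccccc4)c1)[C@@H](O)C3=O | intermediate
27 | hexabenzyl ether of the target, lower unit (2'R,3'S,4'S) | c1ccccc1COc1ccc2c(c1)O[C@H](c1ccc(OCc4ccccc4)c(OCc4ccccc4)c1)[C@@H](O)[C@H]2c1cc3c(cc1OCc4ccccc4)O[C@H](c1ccc(OCc4ccccc4)c(OCc4ccccc4)c1)[C@@H](O)[C@H]3O | intermediate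
28 | CNP0280090.1, fisetinidol-(4β→6)-fisetinidol-4β-ol | Oc1ccc2c(c1)O[C@H](c1ccc(O)c(O)c1)[C@@H](O)[C@H]2c1cc2c(cc1O)O[C@H](c1ccc(O)c(O)c1)[C@@H](O)[C@H]2O | target

**Step count and risks**

Total step count: 17. Longest linear sequence: 16 (steps 1–10 and 12–17; step 11 is a one-step side branch).

Steps most likely to fail:

Step 8. The chain may be parked as its unreactive diketonate so that enolisation at C6' is too rare. O-cyclisation onto C5' may outrun the aldol closure. Hydroxide may also strip C5' off by retro-Claisen deformylation.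
The fallback forms the same two bonds in the reverse order by two separate known operations, setting out from lactone 11. The lithium enolate of 11 (LiN(i-Pr)2, THF, −78 °C) would displace methoxide from C5' of 12 by conjugate addition–elimination. This is the known ketovinylation of ester enolates by β-alkoxyvinyl ketones, and it gives the α-(3-oxobut-1-enyl) lactone F1. NaOMe in MeOH at reflux would then equilibrate the enone geometry through the dienolate and close C8' onto C7' by a Dieckmann-type acylation. That is the closure used for cyclohexane-1,3-diones and resorcinols from 5-oxohexanoates. O3 is released and the product tautomerises to the arene, which returns the route at 16.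

Step 16. Facial selectivity may be poor if the neighbouring lithium alkoxide at O3' guides the hydride to the β face, which would lead to the 3',4'-trans alcohol.
The fallback gives up kinetic control, setting out from 26. NaBH4 in THF–MeOH would deliberately give the 2',3'-trans-3',4'-trans diol F2 by axial attack. C4' would then be equilibrated by solvolysis through its p-alkoxybenzylic cation in dilute aqueous AcOH–THF, the C4 epimerisation known for flavan-3,4-diols. The 3',4'-cis isomer is separated and the trans isomer recycled, which returns the route at 27.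

Step 17. The benzylic C4'–O bond may be over-reduced once O7' is freed, because a p-hydroxybenzyl alcohol is prone to hydrogenolysis.
The fallback swaps the protecting groups before that alcohol exists, setting out from 26. Hydrogenolysis (H2, Pd(OH)2/C) at the ketone stage would give the free-phenolic dihydroflavonol F3. TBSCl and imidazole in DMF at 0 °C would cap the six phenols to give the hexakis(silyl ether) ketone F4. LiBH(s-Bu)3 would then give the hexakis(silyl ether) 3',4'-cis diol F5. Et3N·3HF in THF would remove the silyl groups without any reducing agent, which returns the route at 28.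

**Further compounds**

F1 | step 8 | α-[(E)-3-oxobut-1-enyl] derivative of lactone 11 (substituent on C6', both C6' epimers) | c1ccccc1COc1ccc2c(c1)O[C@H](c1ccc(OCc4ccccc4)c(OCc4ccccc4)c1)[C@@H](O3)[C@H]2C(/C=C/C(C)=O)C3=O
F2 | step 16 | hexabenzyl (2'R,3'S,4'R) 2',3'-trans-3',4'-trans diol | c1ccccc1COc1ccc2c(c1)O[C@H](c1ccc(OCc4ccccc4)c(OCc4ccccc4)c1)[C@@H](O)[C@H]2c1cc3c(cc1OCc4ccccc4)O[C@H](c1ccc(OCc4ccccc4)c(OCc4ccccc4)c1)[C@@H](O)[C@@H]3O
F3 | step 17 | free-phenolic (2'R,3'R)-dihydroflavonol | Oc1ccc2c(c1)O[C@H](c1ccc(O)c(O)c1)[C@@H](O)[C@H]2c1cc3c(cc1O)O[C@H](c1ccc(O)c(O)c1)[C@@H](O)C3=O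
F4 | step 17 | hexakis(tert-butyldimethylsilyl) aryl ether of F3 | CC(C)(C)[Si](C)(C)Oc1ccc2c(c1)O[C@H](c1ccc(O[Si](C)(C)C(C)(C)C)c(O[Si](C)(C)C(C)(C)C)c1)[C@@H](O)[C@H]2c1cc3c(cc1O[Si](C)(C)C(C)(C)C)O[C@H](c1ccc(O[Si](C)(C)C(C)(C)C)c(O[Si](C)(C)C(C)(C)C)c1)[C@@H](O)C3=O
F5 | step 17 | hexakis(tert-butyldimethylsilyl) aryl ether of the target | CC(C)(C)[Si](C)(C)Oc1ccc2c(c1)O[C@H](c1ccc(O[Si](C)(C)C(C)(C)C)c(O[Si](C)(C)C(C)(C)C)c1)[C@@H](O)[C@H]2c1cc3c(cc1O[Si](C)(C)C(C)(C)C)O[C@H](c1ccc(O[Si](C)(C)C(C)(C)C)c(O[Si](C)(C)C(C)(C)C)c1)[C@@H](O)[C@H]3O
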